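## Retrosynthetic overview

1. The target is methyl gyrophorate, an achiral tridepside of three orsellinate rings: ring A (methyl ester end, unprimed locants), ring B (centre, primed) and ring C (free resorcinol end, doubly primed). The last operation is hydrogenolysis of benzyl ethers at O-2', O-2'' and O-4''.
2. Feature used: the ring B carboxyl carbon is a single carbon between C1' (flanked by 2'-O and 6'-CH3) and O-4 of ring A. C1' lies para to O-4' and ortho to O-2' of an orcinol nucleus, which is where an electrophilic halogen can be placed.
3. Key disconnection: both bonds at that carbon, C1'–C(=O) and C(=O)–O-4, are cut together. This gives a ring B aryl iodide that already carries ring C, carbon monoxide and methyl orsellinate.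
4. The iodide comes from 4-iodoorcinol. Its uncrowded hydroxyl is acylated with 2,4-bis(benzyloxy)-6-methylbenzoyl chloride (made from methyl orsellinate), and the hydroxyl next to iodine is then benzylated.
5. No ring is built. All three benzene rings are bought intact and joined in the order C to B, then B to A.

Key step: step 6

Assumption: neutral orcinol is taken to accept iodine from NIS in an aprotic, base-free medium at C4 (next to CH3), the site of its chlorination and bromination, and not at C2, the site favoured by aqueous I2/NaHCO3.

## Route

Step 1
Reactants: 1 methyl orsellinate (methyl 2,4-dihydroxy-6-methylbenzoate)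
Product: 2 methyl 2,4-bis(benzyloxy)-6-methylbenzoate
Conditions: BnBr (2.5 equiv), K2CO3 (3 equiv), DMF, 70 °C
Reagents that add atoms: benzyl bromide, BrCc1ccccc1
Why: Williamson ether synthesis; warm DMF with excess carbonate also alkylates the hydrogen-bonded 2-hydroxyl, and the crowded methyl ester is untouched.

Step 2
Reactants: 2 methyl 2,4-bis(benzyloxy)-6-methylbenzoate
Product: 3 2,4-bis(benzyloxy)-6-methylbenzoic acid
Conditions: KOH, DMSO/H2O, 95 °C; then cold aq. HCl
Reagents that add atoms: potassium hydroxide, [K+].[OH-] (oxygen of the new carboxyl OH)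
Why: Saponification of a di-ortho-substituted benzoate needs poorly solvated hydroxide in hot aqueous DMSO, which benzyl aryl ethers tolerate, and cold acidification avoids decarboxylation of the electron-rich acid.

Step 3
Reactants: 4 orcinol (5-methylbenzene-1,3-diol)
Product: 5 4-iodoorcinol (4-iodo-5-methylbenzene-1,3-diol; iodine between CH3 and one OH)
Conditions: NIS (1.0 equiv, added slowly), MeCN, −20 → 0 °C, dark
Reagents that add atoms: N-iodosuccinimide, O=C1CCC(=O)N1I
Why: Electrophilic aromatic iodination of the neutral phenol should go para to one hydroxyl and ortho to the other (C4), as halogenation of 5-alkylresorcinols does without base, while one equivalent of NIS at low temperature limits 4,6-diiodination and the phenoxide protocol that targets C2 is avoided.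

Step 4
Reactants: 3 2,4-bis(benzyloxy)-6-methylbenzoic acid; 5 4-iodoorcinol
Product: 7 3-hydroxy-4-iodo-5-methylphenyl 2,4-bis(benzyloxy)-6-methylbenzoate, via 2,4-bis(benzyloxy)-6-methylbenzoyl chloride 6 (not isolated)
Conditions: (COCl)2, cat. DMF, CH2Cl2, 0 °C → rt, evaporate from toluene; then 5 (1.3 equiv), pyridine, cat. DMAP, CH2Cl2, −10 °C → rt
Reagents that add atoms: oxalyl chloride, O=C(Cl)C(=O)Cl (supplies the chlorine of 6; no atom of it remains in 7)
Why: Vilsmeier-catalysed acid chloride formation is followed by Einhorn-type acylation in pyridine, in which the di-ortho-substituted aroyl donor should choose the hydroxyl flanked by two hydrogens over the one crowded by iodine, and the absence of a strong base keeps the more acidic iodine-flanked hydroxyl from reacting as its phenoxide.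

Step 5
Reactants: 7 3-hydroxy-4-iodo-5-methylphenyl 2,4-bis(benzyloxy)-6-methylbenzoate
Product: 8 3-(benzyloxy)-4-iodo-5-methylphenyl 2,4-bis(benzyloxy)-6-methylbenzoate
Conditions: BnBr, K2CO3, acetone, 50 °C
Reagents that add atoms: benzyl bromide, BrCc1ccccc1
Why: Williamson ether synthesis on the acidic ortho-iodophenol; the aryl ester is meta to the phenoxide, which rules out intramolecular migration, and its di-ortho-substituted carbonyl resists intermolecular exchange under mild carbonate conditions.

Step 6
Reactants: 8 3-(benzyloxy)-4-iodo-5-methylphenyl 2,4-bis(benzyloxy)-6-methylbenzoate; 9 carbon monoxide; 1 methyl orsellinate (1.5 equiv)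
Product: 10 methyl 4-{[2-(benzyloxy)-4-{[2,4-bis(benzyloxy)-6-methylbenzoyl]oxy}-6-methylbenzoyl]oxy}-2-hydroxy-6-methylbenzoate (2',2'',4''-tri-O-benzyl methyl gyrophorate)
Conditions: Pd(dba)2 (5 mol %), Xantphos (6 mol %), Et3N (2 equiv), 4 Å MS, toluene, CO (5 bar), 90 °C
Reagents that add atoms: carbon monoxide (9), [C-]#[O+]
Why: Zerovalent palladium inserts into the C1'–I bond of 8, CO undergoes migratory insertion to give the aroylpalladium iodide, the triethylammonium 4-phenoxide of 1 displaces iodide at palladium, and reductive elimination forms the C(=O)–O-4 bond and returns the catalyst, so that C1'–C(=O) and C(=O)–O are made in one operation. The reaction type is the known Heck-type aryloxycarbonylation of aryl iodides with phenols, applied here to a di-ortho-substituted iodide, and the wide-bite-angle Xantphos is chosen because it speeds acyl–oxygen reductive elimination. No ring is closed and no stereocentre is created. Site selectivity in 1 rests on the 2-hydroxyl being held in a six-membered hydrogen bond to the ester carbonyl and shielded by it, while the 4-hydroxyl, para to the ester, is the more acidic and the only one ionised by Et3N. Carbonylation should outrun direct diaryl ether formation because CO insertion relieves the strain of an aryl–palladium bond flanked by CH3 and OBn and is driven by 5 bar of CO, whereas aryl–oxygen reductive elimination from such a complex is slow. The amine base in place of carbonate or carboxylate, the acetate-free palladium source and the molecular sieves are meant to hold back cyclopalladation of the neighbouring benzyl ether, exchange at the crowded B–C ester and hydroxycarbonylation.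

Step 7
Reactants: 10 2',2'',4''-tri-O-benzyl methyl gyrophorate
Product: 11 methyl gyrophorate (methyl 4-{[4-{[2,4-dihydroxy-6-methylbenzoyl]oxy}-2-hydroxy-6-methylbenzoyl]oxy}-2-hydroxy-6-methylbenzoate), the target
Conditions: H2 (1 atm), Pd/C (10 wt % Pd), EtOAc, rt
Reagents that add atoms: none
Why: Catalytic hydrogenolysis cleaves the three benzyl aryl ethers under neutral conditions that leave aryl esters and the methyl ester intact, and the non-nucleophilic solvent excludes alcoholysis of the depside links.

## Compound list

1 | methyl orsellinate (methyl 2,4-dihydroxy-6-methylbenzoate) | COC(=O)c1c(C)cc(O)cc1O | starting material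
2 | methyl 2,4-bis(benzyloxy)-6-methylbenzoate | COC(=O)c1c(C)cc(OCc2ccccc2)cc1OCc1ccccc1 | intermediate
3 | 2,4-bis(benzyloxy)-6-methylbenzoic acid | Cc1cc(OCc2ccccc2)cc(OCc2ccccc2)c1C(=O)O | intermediate
4 | orcinol (5-methylbenzene-1,3-diol) | Cc1cc(O)cc(O)c1 | starting material
5 | 4-iodoorcinol (4-iodo-5-methylbenzene-1,3-diol) | Cc1cc(O)cc(O)c1I | intermediate
6 | 2,4-bis(benzyloxy)-6-methylbenzoyl chloride (not isolated) | Cc1cc(OCc2ccccc2)cc(OCc2ccccc2)c1C(=O)Cl | intermediate
7 | 3-hydroxy-4-iodo-5-methylphenyl 2,4-bis(benzyloxy)-6-methylbenzoate | Cc1cc(OC(=O)c2c(C)cc(OCc3ccccc3)cc2OCc2ccccc2)cc(O)c1I | intermediate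
8 | 3-(benzyloxy)-4-iodo-5-methylphenyl 2,4-bis(benzyloxy)-6-methylbenzoate | Cc1cc(OC(=O)c2c(C)cc(OCc3ccccc3)cc2OCc2ccccc2)cc(OCc2ccccc2)c1I | intermediate
9 | carbon monoxide | [C-]#[O+] | starting material
10 | 2',2'',4''-tri-O-benzyl methyl gyrophorate | COC(=O)c1c(C)cc(OC(=O)c2c(C)cc(OC(=O)c3c(C)cc(OCc4ccccc4)cc3OCc3ccccc3)cc2OCc2ccccc2)cc1O | intermediate
11 | methyl gyrophorate (CNP0212402.0; no stereocentres) | COC(=O)c1c(C)cc(OC(=O)c2c(C)cc(OC(=O)c3c(C)cc(O)cc3O)cc2O)cc1O | target

## Step count and risks

Total step count: 7.
Longest linear sequence: 6 steps (1, 2, 4, 5, 6, 7, from methyl orsellinate). The orcinol branch joins at step 4.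

**Step 6.**
- Risk: capture of the crowded aroylpalladium intermediate by the weakly nucleophilic phenoxide may be slow. Hydrodeiodination, palladation of the phenyl ring of the neighbouring benzyl ether, or phenoxide-induced exchange at the B–C ester could then take over.
- Fallback: it sets out from 8 and separates the two bond formations without palladium.
- Iodine–magnesium exchange with iPrMgCl·LiCl in THF at −20 °C should give the arylmagnesium chloride F1. The alkoxy group beside iodine assists the exchange, and the di-ortho-substituted aryl ester should be tolerated at this temperature.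
- A CO2 quench and acidic work-up give 2-(benzyloxy)-4-{[2,4-bis(benzyloxy)-6-methylbenzoyl]oxy}-6-methylbenzoic acid F2.
- This acid is condensed with 1 by trifluoroacetic anhydride in toluene at rt, the mixed-anhydride esterification suited to di-ortho-substituted depside acids, which again engages only the 4-hydroxyl. The fallback comes back to the route at 10.

**Step 4.**
- Risk: discrimination between the two hydroxyls of 5 may be insufficient, and double acylation may occur, both at the expense of acid 3.
- Fallback: it sets out from 5 and moves the differentiation onto a cheap, much bulkier reagent.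
- TIPSCl and imidazole in CH2Cl2 at 0 °C should silylate only the uncrowded hydroxyl, giving 2-iodo-3-methyl-5-(triisopropylsilyloxy)phenol F3.
- BnBr and K2CO3 in acetone give [3-(benzyloxy)-4-iodo-5-methylphenoxy]triisopropylsilane F4.
- Bu4NF in THF at 0 °C frees 3-(benzyloxy)-4-iodo-5-methylphenol F5.
- Its single hydroxyl is acylated with 6 (pyridine, cat. DMAP, CH2Cl2). The fallback comes back to the route at 8.

**Step 3.**
- Risk: iodine may be delivered partly to C2 between the hydroxyls or twice (C4 and C6), and it may migrate under traces of acid.
- Fallback: it sets out from 4 and fixes the site with ether groups.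
- MeI and K2CO3 in acetone give 3,5-dimethoxytoluene F6.
- NIS in MeCN at rt iodinates next to the methyl group, the established halogenation site of orcinol dialkyl ethers because C2 is shielded by two alkoxy groups. This gives 2-iodo-1,5-dimethoxy-3-methylbenzene F7.
- BBr3 in CH2Cl2 (−78 → 0 °C, quench into cold aqueous NaHCO3) cleaves both methyl ethers. The fallback comes back to the route at 5.

## Further compounds

F1 | step 6 | {2-(benzyloxy)-4-{[2,4-bis(benzyloxy)-6-methylbenzoyl]oxy}-6-methylphenyl}magnesium chloride | Cc1cc(OC(=O)c2c(C)cc(OCc3ccccc3)cc2OCc2ccccc2)cc(OCc2ccccc2)c1[Mg]Cl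
F2 | step 6 | 2-(benzyloxy)-4-{[2,4-bis(benzyloxy)-6-methylbenzoyl]oxy}-6-methylbenzoic acid | Cc1cc(OC(=O)c2c(C)cc(OCc3ccccc3)cc2OCc2ccccc2)cc(OCc2ccccc2)c1C(=O)O
F3 | step 4 | 2-iodo-3-methyl-5-(triisopropylsilyloxy)phenol | Cc1cc(O[Si](C(C)C)(C(C)C)C(C)C)cc(O)c1I
F4 | step 4 | [3-(benzyloxy)-4-iodo-5-methylphenoxy]triisopropylsilane | Cc1cc(O[Si](C(C)C)(C(C)C)C(C)C)cc(OCc2ccccc2)c1I
F5 | step 4 | 3-(benzyloxy)-4-iodo-5-methylphenol | Cc1cc(O)cc(OCc2ccccc2)c1I
F6 | step 3 | 3,5-dimethoxytoluene | COc1cc(C)cc(OC)c1
F7 | step 3 | 2-iodo-1,5-dimethoxy-3-methylbenzene | COc1cc(C)c(I)c(OC)c1
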